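Theta carries 4.00 times the partner of epsilon on the same substrate, yet its target levels off at 43.9% against 24.5%, just 1.79 times as much. So I read epsilon as stopped by its partner, the limiting reagent, and theta as stopped by its substrate, though neither run shows those amounts.

the same everywhere: substrate 0.50 M (fed, over 40 h)
- epsilon: partner 0.30 M; run made earlier
- theta: partner 1.2 M; run made earlier
- flask: partner 0.600 M; time 15 d

| run | time / d | target / % |
|---|---|---|
| epsilon | 1.04 | 19.7 |
| epsilon | 1.67 | 24.4 |
| epsilon | 3.00 | 24.1 |
| epsilon | 6.00 | 25.4 |
| epsilon | 12.0 | 24.2 |
| theta | 1.04 | 25.8 |
| theta | 3.00 | 44.8 |
| theta | 6.00 | 43.8 |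
| theta | 8.00 | 43.7 |
| theta | 12.0 | 43.5 |

(scatter of a reading: 1 percentage point)

- what was read earlier has a scatter of 1 percentage point, one standard deviation
- percentages count the whole charge, also what has not yet gone in
- the reaction counts as stopped when no species that holds the substrate changes by six tenths of a point or more over the second half of the time

- at 15 d, what has stopped the reaction, if anything has (the partner has run out first / it is still moving / all of the substrate has reacted)
- the target standing at 15 d, as a percentage of the substrate charged

Epsilon gives 2.45 for the partner bill, the partner charged per target formed in a run that partner ends. If the flask's substrate all reacts with the share read from theta's plateau, it makes 0.220 M of target, and at that bill this asks 0.538 M of partner. The flask has 0.600 M, so I expect substrate to end it, with target near 43.9%, but by a margin of just 0.0620 M.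

The forecast says the same of the ending: all of the substrate has reacted, with target at 43%. In its words, “The flask has 0.60 M partner against 0.50 M substrate, so substrate runs out first.”

The flask gives otherwise: the partner has run out first, with target at 41.0%. At 15.0 d it holds 7.0% of its substrate and 0% of its partner.

    substrate + partner → target (k = 0.0170 L mol⁻¹ min⁻¹)
    substrate + partner → second isomer (k = 0.0160 L mol⁻¹ min⁻¹)
    2 partner → homo dimer (k = 2.80 × 10⁻⁴ L mol⁻¹ min⁻¹)
    substrate + partner → isomer of the product (k = 0.00550 L mol⁻¹ min⁻¹)

In the flask the bill came to 2.92, above the 2.45 read from epsilon, and you find 0.135 M of its partner in 0.0676 M of homo dimer, two to each dimer. Now take the neighbour charged with 1.2 M of substrate and the same partner. At epsilon's bill it asks 1.29 M of partner against 0.600 M, so partner should end it at 0.245 M of target, or 20.4% of its charge. That neighbour stands at 19.3% of target at 15.0 d, with 0% of its partner and 56.3% of its substrate left.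

Readings and results are simulated with constants of no real substance; the scatter is artificial.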